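Read one clock off the earlier runs before anything else; the flasks below differ in how the charges go in, and first product is what counts.

| flask | starting material | coupling partner | remark | time |
|---|---|---|---|---|
| maple | 20 mM | 2 equiv | run made earlier |  |
| cedar | 20 mM | 1 equiv | run made earlier |  |
| grey | 20 mM | 2.00 equiv | everything together at the start | 8.0 min |
| red | 20 mM (fed, over 5.0 min) | 2.00 equiv | all else is in the flask from the start; the feed brings no volume worth counting | 8.0 min |
| violet | 20 mM | 2.00 equiv (in portions, 4, over 5.0 min) | first portion at the start, last at 5.0 min | 8.0 min |
| amber | 20 mM | 2.00 equiv (fed, over 5.0 min) | all else is in the flask from the start; the feed brings no volume worth counting | 8.0 min |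
| teal | 20 mM | 2.00 equiv (fed, over 80 s) | all else is in the flask from the start; the feed brings no volume worth counting | 8.0 min |

- maple (time / min: first product / %, starting material / %): 0.667: 22, 65; 2.00: 27, 38; 4.00: 31, 27; 6.00: 29, 20; 8.00: 33, 19
- cedar (time / s: first product / %, starting material / %): 10.0: 3, 91; 25.0: 10, 89; 40.0: 14, 77; 60.0: 19, 72; 90.0: 22, 64

(readings scatter by 1.5 percentage points)

1. the best flask by amount of first product, in percent of the starting material charged; "all alike" if 1.5 percentage points covers them all (grey / red / violet / amber / teal / all alike)
2. amount of first product at the end, in percent of the starting material charged, grey
3. amount of first product at the end, in percent of the starting material charged, red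
4. amount of first product at the end, in percent of the starting material charged, violet
5. amount of first product at the end, in percent of the starting material charged, amber
6. amount of first product at the end, in percent of the starting material charged, teal

- what is said of first product includes crystals
- crystals is a solid; its amount is given per volume of the solution
- candidate steps: starting material + coupling partner -> first product; coupling partner + first product -> double product; coupling partner + double product -> triple product; coupling partner + triple product -> tetra adduct; crystals <-> first product

The first maple reading gives 1.55 min for τ, the time in which starting material falls by a factor e at 2 equiv of coupling partner, a pseudo-first-order lifetime. Cedar, with half the partner, reads 3.04 min from its value at 60.0 s, twice as long, so I let τ go inversely with partner.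

Now I climb the ladder, fastest first. Teal's feed of 80 s ends sooner than τ, so teal has its partner in before the clock has run once, and I expect it to match grey. The next rung, τ itself, is my crossing: at these charges I expect a shorter feed to leave the pace to the chemistry, and a longer one to hand it to the addition. The slow addition of 5.0 min is longer than τ, at 3.23 clocks, so I expect red, violet and amber to part from grey. The top rung is the run itself: 8.00 min is 5.16 clocks, which at a steady τ leaves 0.573% of starting material. Yet maple reads 19%, more than that, so I read partner as going to the later steps too, and τ as lengthening late in maple.

The forecast names amber as best, with grey 32%, red 19%, violet 35%, amber 36% and teal 33%, holding that “Feeding partner keeps the same selectivity curve but gives crystallisation more time”. My clock gives pairings, not yields.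

The flasks give grey 33.2%, red 27.4%, violet 41.6%, amber 39.4% and teal 34.2%, and the most first product stands in violet.

    starting material + coupling partner → first product (k = 19.0 M⁻¹ min⁻¹)
    coupling partner + first product → double product (k = 58.0 M⁻¹ min⁻¹)
    coupling partner + double product → triple product (k = 46.0 M⁻¹ min⁻¹)
    coupling partner + triple product → tetra adduct (k = 8.30 M⁻¹ min⁻¹)
    crystals ⇌ first product, rate k5*(cs5 - [first product]) while solid is left; crystals form when [first product] > cs5 (solubility = 0.450 mM, k = 0.850 min⁻¹)

Teal lies less than 1.5 percentage points above grey, while amber lies 6.2 points above it and red 5.8 points below it. Now take a neighbour of red, the same flask at 5.0 mM of starting material with the equivalents held. Its partner is thinner by a factor 4.00, so I put τ at 6.19 min, longer than the feed. Starting material arrives on average 5.50 min before the end, so at a steady τ I reckon 41.1% left. The neighbour ends with partner at 50.8% of its own charge, starting material at 48.4% and first product at 22.9%.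

Readings and results stem from a simulated flask from invented constants; scatter was added.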